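Take the substrate reacted and the target found in a run, and look at the gap between them.

| setting | autumn | winter | flask |
|---|---|---|---|
| substrate | 0.050 M | 0.20 M | 0.10 M |
| reagent in the second phase | 1.1 equiv | 1.1 equiv | 1.10 equiv |
| remark | run made earlier | run made earlier |  |
| time |  |  | 30 h |
| volume of the second phase over the first |  |  | 0.50 |

- autumn (time / h: target / %, substrate / %): 2.00: 0.4, 99.7; 4.00: 0, 98.5; 6.00: 2.9, 99.7; 12.0: 4.1, 95.8; 25.0: 14.6, 82.8
- winter (time / h: target / %, substrate / %): 2.00: 0.1, 98.5; 4.00: 3.0, 98.6; 6.00: 5.5, 93.6; 12.0: 9.7, 86.1; 25.0: 19.1, 66.5

(scatter of a reading: 1 percentage point)

- a species is counted by the substrate in it: one side product counts as two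
- in the second phase: reagent in the second phase; everything else is in the first
- charges count per volume of the first phase; a concentration in a rate is the amount of a species over the volume of its own phase; every rate counts per litre of the first phase
- the earlier runs were read with a standard deviation of 1 percentage point
- what may be going on: reagent in the reaction phase <-> reagent in the second phase; substrate + reagent in the reaction phase -> target; reagent in the reaction phase + target -> over-reacted product; substrate + target -> side product; reagent in the reaction phase + target -> over-reaction product
- the earlier runs hold the two phases in the same ratio of volumes as the flask asked about

1. how much target there is at 30 h, in percent of the substrate charged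
2. part of the substrate charged that has reacted at 30 h

Two chemists read these runs differently. The first holds that reacted substrate stays as target: in the autumn run at 12.0 h the substrate has lost 4.20% and the target reads 4.1%, and at 25.0 h the gap is 2.6 percentage points, with readings good to 1 point. On that view the target in the flask equals its reacted share, 31% on the forecast's conversion.

The second answers with the winter run at 25.0 h, where the gap reads 14 points, larger than in autumn. She sees consecutive reactions: target must exist before it can be used, so she expects the gap to grow with the square of conversion. Winter reads 1.28 for her loss coefficient, the gap over the square of the fraction reacted. Autumn reads 0.879, from a gap smaller than winter's and so less sure.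

The forecast also puts the target below the reacted share: 21.5% of target (18% to 25%) and 31% reacted (26% to 36%), its ground being that “loss of target is strongly concentration dependent”. My own reckoning differs: the winter coefficient at that conversion leaves 18.7%, less than the forecast's target.

At 30 h the flask gives 18.3% of target with 30.7% reacted.

    reagent in the reaction phase ⇌ reagent in the second phase, rate k1*([reagent in the reaction phase] - [reagent in the second phase]/K1) per volume of the first phase (partition coefficient = 1.90, kL = 3.40 × 10⁻⁴ /min)
    substrate + reagent in the reaction phase → target (k = 0.0160 /M/min)
    reagent in the reaction phase + target → over-reacted product (k = 0.0250 /M/min)
    substrate + target → side product (k = 0.00210 /M/min)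
    reagent in the reaction phase + target → over-reaction product (k = 0.00300 /M/min)

The flask's gap is 12 points, and the coefficient on its conversion gives 12 points. The first chemist's view fits the early part of this flask: at 3.00 h it has reacted 0.899% and holds 0.869% of target. A neighbouring flask with 0.025 M of substrate has reacted 13.5% at 30.0 h, so the coefficient predicts a gap of 2.3 points and 11.2% of target; that flask holds 11.2%.

The runs come from a simulation with constants of no real substance; noise was put on by code.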